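**Plan**

- Retrosynthesis: the two O–CH3 bonds on rings A and C are cut last. Ring D is then cut at C1–C2 and C3–C4, once C1 and C4 are re-bridged by oxygen, which leads back to a 2-(2-arylethyl)furan and vinylene carbonate.
- Enabling feature: ring D carries the ethylene chain on C1, hydroxyls on C2 and C3, and hydrogens on C4–C6. C1 is the alkylated α-carbon of a furan, C4–C6 are its other three ring carbons, and C2/C3 are the two oxygen-bearing carbons of a symmetric dienophile.
- The furan precursor is cut at both Ar–CH2CH2–Ar links (Wittig alkenes, saturated later) and at the ring B–O bond of the diaryl ether (SNAr).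
- Forward: ring C (as a nitrile) is joined to ring B by SNAr and ring A is added by Wittig olefination. The nitrile is reduced to the aldehyde and the furan is added by a second Wittig olefination. Both alkenes are saturated with diimide, ring D is built by [4+2] cycloaddition and dehydrative aromatisation, and the methyl ethers are cleaved.
- Stereochemistry: the target has no stereocentre. The four centres of the racemic oxanorbornene adduct and the alkene geometries of the Wittig products are transient and are erased before the end.

Key step: step 7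

Remark: the Wittig products are expected as E/Z mixtures (E isomers drawn) and the cycloadduct as a racemic exo/endo mixture (exo drawn); both features disappear later, so no separation is planned.

**Route**

Step 1
Reactants: 1 3-hydroxy-4-methoxybenzonitrile; 2 4-fluorobenzaldehyde
Product: 3 3-(4-formylphenoxy)-4-methoxybenzonitrile
Conditions: K2CO3, DMF, 120 °C
Reagents that add atoms: none
Why: Nucleophilic aromatic substitution (SNAr), in which the para-formyl group activates the fluoride toward the phenoxide of 1, while the nitrile keeps the future ring C aldehyde masked so the two carbonyl carbons stay distinguishable.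

Step 2
Reactants: 3 3-(4-formylphenoxy)-4-methoxybenzonitrile; 4 (3-methoxybenzyl)triphenylphosphonium chloride
Product: 6 4-methoxy-3-{4-[2-(3-methoxyphenyl)ethenyl]phenoxy}benzonitrile (E/Z mixture expected; E drawn), via benzylidenephosphorane 5 (not isolated)
Conditions: KOtBu, THF, 0 °C → rt
Reagents that add atoms: none
Why: Wittig olefination of the aryl aldehyde with the semistabilised ylide; the nitrile is inert to the ylide and the alkene geometry is irrelevant because the double bond is saturated in step 6.

Step 3
Reactants: 6 4-methoxy-3-{4-[2-(3-methoxyphenyl)ethenyl]phenoxy}benzonitrile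
Product: 8 4-methoxy-3-{4-[2-(3-methoxyphenyl)ethenyl]phenoxy}benzaldehyde, via N-aluminated aldimine 7 (not isolated)
Conditions: i-Bu2AlH, CH2Cl2, −78 → 0 °C; then 1 M HCl, 0 °C
Reagents that add atoms: water, O
Why: Half-reduction of an aryl nitrile with i-Bu2AlH stops at the N-aluminated aldimine, which hydrolyses to the aldehyde on acidic work-up; the stilbene and the ethers are untouched.

Step 4
Reactants: 9 furfuryl alcohol (furan-2-ylmethanol)
Product: 10 (furan-2-ylmethyl)triphenylphosphonium bromide
Conditions: PPh3·HBr, MeCN, reflux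
Reagents that add atoms: triphenylphosphine hydrobromide, Br.P(c1ccccc1)(c1ccccc1)c1ccccc1
Why: Direct alcohol-to-phosphonium conversion, in which protonation gives the stabilised furfuryl electrophile and triphenylphosphine captures it by substitution and quaternisation before it can oligomerise.

Step 5
Reactants: 8 4-methoxy-3-{4-[2-(3-methoxyphenyl)ethenyl]phenoxy}benzaldehyde; 10 (furan-2-ylmethyl)triphenylphosphonium bromide
Product: 12 2-[2-(4-methoxy-3-{4-[2-(3-methoxyphenyl)ethenyl]phenoxy}phenyl)ethenyl]furan (mixture of alkene isomers expected; E,E drawn), via furfurylidenephosphorane 11 (not isolated)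
Conditions: KOtBu, THF, 0 °C → rt
Reagents that add atoms: none
Why: Wittig olefination of the ring C aldehyde with the furfuryl ylide joins the furan through the two carbons that become the ring C–ring D ethylene link.

Step 6
Reactants: 12 2-[2-(4-methoxy-3-{4-[2-(3-methoxyphenyl)ethenyl]phenoxy}phenyl)ethenyl]furan
Product: 13 2-[2-(4-methoxy-3-{4-[2-(3-methoxyphenyl)ethyl]phenoxy}phenyl)ethyl]furan
Conditions: TsNHNH2 (excess), NaOAc, THF/H2O, reflux
Reagents that add atoms: none
Why: Diimide reduction transfers two hydrogens in a concerted syn fashion to both disubstituted alkenes and cannot touch the aromatic furan, which hydrogenation over a palladium catalyst might saturate.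

Step 7
Reactants: 13 2-[2-(4-methoxy-3-{4-[2-(3-methoxyphenyl)ethyl]phenoxy}phenyl)ethyl]furan; 14 vinylene carbonate
Product: 15 racemic 4-[2-(4-methoxy-3-{4-[2-(3-methoxyphenyl)ethyl]phenoxy}phenyl)ethyl]-3a,4,7,7a-tetrahydro-4,7-epoxy-1,3-benzodioxol-2-one (7-oxanorbornene cis-carbonate; exo isomer drawn, endo isomer also expected)
Conditions: 14 (neat, large excess), BHT (cat.), sealed tube, 125 °C; recovered 13 recycled
Reagents that add atoms: none
Why: This is a concerted, suprafacial [4+2] cycloaddition in which the furan of 13 is the 4π component and the C=C of 14 the 2π component, forming the bonds that become C1–C2 and C3–C4 of ring D; the closest known reaction is the thermal Diels–Alder reaction of furan and 2-methylfuran with vinylene carbonate. The six-membered carbocycle is closed by this intermolecular cycloaddition in one step, and the furan oxygen becomes the 1,4-bridge of a 7-oxanorbornene. The two carbonate-bearing centres are cis because the dienophile geometry is retained in the suprafacial addition, and the two bridgehead centres are fixed relative to each other by the bicyclic frame; exo versus endo orientation is not controlled and the adduct is racemic, which is harmless because all four centres become sp2 in step 9. The step needs chemoselectivity and conversion, not stereoselectivity: the furan is the only diene in 13, the symmetric dienophile removes any question of orientation, and neat excess 14 with recycling of recovered 13 offsets the reversibility of furan cycloadditions.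

Step 8
Reactants: 15 7-oxanorbornene cis-carbonate
Product: 16 racemic 1-[2-(4-methoxy-3-{4-[2-(3-methoxyphenyl)ethyl]phenoxy}phenyl)ethyl]-7-oxabicyclo[2.2.1]hept-5-ene-2,3-diol (cis-diol; exo,exo drawn)
Conditions: K2CO3 (cat.), MeOH, rt
Reagents that add atoms: none
Why: Base-catalysed transesterification of the five-membered cyclic carbonate with methanol releases the cis-diol without breaking either ring C–O bond, so the configuration is retained and the 7-oxanorbornene is untouched.

Step 9
Reactants: 16 7-oxanorbornene cis-diol
Product: 17 3-[2-(4-methoxy-3-{4-[2-(3-methoxyphenyl)ethyl]phenoxy}phenyl)ethyl]benzene-1,2-diol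
Conditions: TsOH·H2O (cat.), toluene, 70 °C, Ar
Reagents that add atoms: none
Why: Proposed new method: protonation of the bridging oxygen and heterolysis of its bond to the tertiary, allylic, chain-bearing bridgehead should give an allyl cation that collapses by 1,2-hydride shift (or proton loss) from the neighbouring carbinol carbon C2, which is why the free diol and not the carbonate is used, after which the bridge-derived hydroxyl on C4, now allylic and β to the carbonyl, leaves as water and enolisation gives the catechol, a net loss of one water without oxidant; the closest known reaction type is the acid-catalysed dehydrative aromatisation of furan Diels–Alder adducts (7-oxanorbornenes to arenes, 7-oxanorbornadienes to phenols).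

Step 10
Reactants: 17 3-[2-(4-methoxy-3-{4-[2-(3-methoxyphenyl)ethyl]phenoxy}phenyl)ethyl]benzene-1,2-diol
Product: 18 3-[2-(4-hydroxy-3-{4-[2-(3-hydroxyphenyl)ethyl]phenoxy}phenyl)ethyl]benzene-1,2-diol (target CNP0185459.0)
Conditions: BBr3 (excess), CH2Cl2, −78 °C → rt; then H2O
Reagents that add atoms: none
Why: Lewis-acid demethylation of aryl methyl ethers with BBr3 (complexation, then bromide attack at methyl) frees the two phenols, while the diaryl ether, which offers no sp3 carbon for substitution, survives and the catechol is carried as its borate until hydrolysis.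

**Compound list**

1 | 3-hydroxy-4-methoxybenzonitrile | N#Cc1ccc(OC)c(O)c1 | starting material
2 | 4-fluorobenzaldehyde | O=Cc1ccc(F)cc1 | starting material
3 | 3-(4-formylphenoxy)-4-methoxybenzonitrile | N#Cc1ccc(OC)c(Oc2ccc(C=O)cc2)c1 | intermediate
4 | (3-methoxybenzyl)triphenylphosphonium chloride | COc1cccc(C[P+](c2ccccc2)(c2ccccc2)c2ccccc2)c1.[Cl-] | starting material
5 | (3-methoxybenzylidene)triphenylphosphorane (not isolated) | COc1cccc(C=P(c2ccccc2)(c2ccccc2)c2ccccc2)c1 | intermediate
6 | 4-methoxy-3-{4-[(E)-2-(3-methoxyphenyl)ethenyl]phenoxy}benzonitrile (E/Z mixture expected) | N#Cc1ccc(OC)c(Oc2ccc(/C=C/c3cccc(OC)c3)cc2)c1 | intermediate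
7 | N-(diisobutylaluminio)aldimine of 8 (not isolated) | CC(C)C[Al](CC(C)C)N=Cc1ccc(OC)c(Oc2ccc(/C=C/c3cccc(OC)c3)cc2)c1 | intermediate
8 | 4-methoxy-3-{4-[(E)-2-(3-methoxyphenyl)ethenyl]phenoxy}benzaldehyde (E/Z mixture expected) | O=Cc1ccc(OC)c(Oc2ccc(/C=C/c3cccc(OC)c3)cc2)c1 | intermediate
9 | furfuryl alcohol (furan-2-ylmethanol) | OCc1ccco1 | starting material
10 | (furan-2-ylmethyl)triphenylphosphonium bromide | [Br-].C(c1ccco1)[P+](c1ccccc1)(c1ccccc1)c1ccccc1 | intermediate
11 | (furan-2-ylmethylidene)triphenylphosphorane (not isolated) | C(=P(c1ccccc1)(c1ccccc1)c1ccccc1)c1ccco1 | intermediate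
12 | 2-[(E)-2-(4-methoxy-3-{4-[(E)-2-(3-methoxyphenyl)ethenyl]phenoxy}phenyl)ethenyl]furan (isomer mixture expected) | COc1cccc(/C=C/c2ccc(Oc3cc(/C=C/c4ccco4)ccc3OC)cc2)c1 | intermediate
13 | 2-[2-(4-methoxy-3-{4-[2-(3-methoxyphenyl)ethyl]phenoxy}phenyl)ethyl]furan | COc1cccc(CCc2ccc(Oc3cc(CCc4ccco4)ccc3OC)cc2)c1 | intermediate
14 | vinylene carbonate (1,3-dioxol-2-one) | O=C1OC=CO1 | starting material
15 | racemic 7-oxanorbornene cis-carbonate with the 2-arylethyl chain on the bridgehead (exo drawn; endo also expected) | O=C1O[C@H]2[C@@H]3C=C[C@@](CCc4ccc(OC)c(Oc5ccc(CCc6cccc(OC)c6)cc5)c4)(O3)[C@H]2O1 | intermediate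
16 | racemic 1-(2-arylethyl)-7-oxabicyclo[2.2.1]hept-5-ene-2,3-cis-diol (exo,exo drawn) | O[C@H]1[C@@H]2C=C[C@@](CCc3ccc(OC)c(Oc4ccc(CCc5cccc(OC)c5)cc4)c3)(O2)[C@H]1O | intermediate
17 | 3-[2-(4-methoxy-3-{4-[2-(3-methoxyphenyl)ethyl]phenoxy}phenyl)ethyl]benzene-1,2-diol | COc1cccc(CCc2ccc(Oc3cc(CCc4cccc(O)c4O)ccc3OC)cc2)c1 | intermediate
18 | 3-[2-(4-hydroxy-3-{4-[2-(3-hydroxyphenyl)ethyl]phenoxy}phenyl)ethyl]benzene-1,2-diol | Oc1cccc(CCc2ccc(Oc3cc(CCc4cccc(O)c4O)ccc3O)cc2)c1 | target

**Step count and risks**

Total step count: 10. Longest linear sequence: 9 steps (steps 1–3 and 5–10); step 4 is a one-step side branch.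

The three steps most likely to fail:

1. Step 9 (aromatisation). After the bridge ionises, the hydride shift may come from the carbinol carbon next to the unsubstituted bridgehead. A ring hydroxyl other than the bridge-derived one would then be expelled, giving regioisomeric dihydroxyarenes. The tertiary allylic cation may also be trapped by ring C in a Friedel–Crafts spirocyclisation. The fallback uses known chemistry and brings ring D in ready-made. It sets out from aldehyde 8. Wittig olefination with (2,3-dimethoxybenzyl)triphenylphosphonium bromide and KOtBu in THF, through the ylide (2,3-dimethoxybenzylidene)triphenylphosphorane F1, should give the bis-stilbene 1,2-dimethoxy-3-[2-(4-methoxy-3-{4-[2-(3-methoxyphenyl)ethenyl]phenoxy}phenyl)ethenyl]benzene F2. Hydrogenation (H2, Pd/C, EtOAc) should saturate both alkenes to the tetramethyl ether 1,2-dimethoxy-3-[2-(4-methoxy-3-{4-[2-(3-methoxyphenyl)ethyl]phenoxy}phenyl)ethyl]benzene F3. Excess BBr3 in CH2Cl2 should then cleave all four methyl ethers, so the sequence comes back to the route at target 18.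

2. Step 7 (cycloaddition). Cycloreversion at the reaction temperature may hold conversion low, and radical polymerisation of the dienophile may consume it before enough adduct accumulates. The fallback gives up the ring construction and couples a preformed ring D through an alkyne. It sets out from aldehyde 8. Seyferth–Gilbert homologation with the Ohira–Bestmann reagent (dimethyl (1-diazo-2-oxopropyl)phosphonate, K2CO3, MeOH) should give the terminal alkyne 4-ethynyl-1-methoxy-2-{4-[2-(3-methoxyphenyl)ethenyl]phenoxy}benzene F4. Sonogashira coupling with 1-iodo-2,3-dimethoxybenzene (PdCl2(PPh3)2, CuI, Et3N) should give the diarylalkyne 1-[(4-methoxy-3-{4-[2-(3-methoxyphenyl)ethenyl]phenoxy}phenyl)ethynyl]-2,3-dimethoxybenzene F5. Hydrogenation over Pd/C should reduce alkyne and stilbene to the tetramethyl ether F3 described under step 9, and BBr3 returns the sequence to target 18.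

3. Step 4 (phosphonium salt from furfuryl alcohol). Acid-triggered oligomerisation of the furfuryl cation may outrun its capture by the phosphine. The fallback reverses the polarity of the olefination so that the furan enters as stable furfural. It sets out from aldehyde 8. Reduction with NaBH4 in MeOH should give the benzyl alcohol (4-methoxy-3-{4-[2-(3-methoxyphenyl)ethenyl]phenoxy}phenyl)methanol F6. PPh3·HBr in MeCN should convert it into the phosphonium salt (4-methoxy-3-{4-[2-(3-methoxyphenyl)ethenyl]phenoxy}benzyl)triphenylphosphonium bromide F7. Deprotonation with KOtBu in THF gives the ylide (4-methoxy-3-{4-[2-(3-methoxyphenyl)ethenyl]phenoxy}benzylidene)triphenylphosphorane F8, and Wittig olefination with furfural comes back to the route at compound 12.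

**Further compounds**

F1 | step 9 | (2,3-dimethoxybenzylidene)triphenylphosphorane | COc1cccc(C=P(c2ccccc2)(c2ccccc2)c2ccccc2)c1OC
F2 | step 9 | 1,2-dimethoxy-3-[(E)-2-(4-methoxy-3-{4-[(E)-2-(3-methoxyphenyl)ethenyl]phenoxy}phenyl)ethenyl]benzene | COc1cccc(/C=C/c2ccc(Oc3cc(/C=C/c4cccc(OC)c4OC)ccc3OC)cc2)c1
F3 | step 9 | 1,2-dimethoxy-3-[2-(4-methoxy-3-{4-[2-(3-methoxyphenyl)ethyl]phenoxy}phenyl)ethyl]benzene | COc1cccc(CCc2ccc(Oc3cc(CCc4cccc(OC)c4OC)ccc3OC)cc2)c1
F4 | step 7 | 4-ethynyl-1-methoxy-2-{4-[(E)-2-(3-methoxyphenyl)ethenyl]phenoxy}benzene | C#Cc1ccc(OC)c(Oc2ccc(/C=C/c3cccc(OC)c3)cc2)c1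
F5 | step 7 | 1-[(4-methoxy-3-{4-[(E)-2-(3-methoxyphenyl)ethenyl]phenoxy}phenyl)ethynyl]-2,3-dimethoxybenzene | COc1cccc(/C=C/c2ccc(Oc3cc(C#Cc4cccc(OC)c4OC)ccc3OC)cc2)c1
F6 | step 4 | (4-methoxy-3-{4-[(E)-2-(3-methoxyphenyl)ethenyl]phenoxy}phenyl)methanol | OCc1ccc(OC)c(Oc2ccc(/C=C/c3cccc(OC)c3)cc2)c1
F7 | step 4 | (4-methoxy-3-{4-[(E)-2-(3-methoxyphenyl)ethenyl]phenoxy}benzyl)triphenylphosphonium bromide | COc1ccc(C[P+](c2ccccc2)(c2ccccc2)c2ccccc2)cc1Oc1ccc(/C=C/c2cccc(OC)c2)cc1.[Br-]
F8 | step 4 | (4-methoxy-3-{4-[(E)-2-(3-methoxyphenyl)ethenyl]phenoxy}benzylidene)triphenylphosphorane | COc1ccc(C=P(c2ccccc2)(c2ccccc2)c2ccccc2)cc1Oc1ccc(/C=C/c2cccc(OC)c2)cc1
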